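## Retrosynthetic overview

1. The target is cut at the C9 ester into the C9 alcohol and (2S,3S)-2,3-dimethyloxirane-2-carboxylic acid (Sharpless epoxidation of (Z)-2-methylbut-2-en-1-ol, then oxidation).
2. The C9 alcohol comes from the C9 ketone by hydroxyl-directed reduction; the α-methylene lactone from a C6 acrylate and the C7 ketone (intramolecular Morita–Baylis–Hillman); the C8 acetate from α-acetoxylation of a macrocyclic β-diketone.
3. The ten-membered ring comes from the six-membered ring A by a Grob-type ring expansion of a decalin aldolate formed in the flask. This step also makes the (E)-C4=C5 alkene; the (Z)-C1=C10 alkene is carried over from the cyclohexenone.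
4. The fragmentation precursor comes from a proline aldol of hydroxyacetone with 2-formyl-2,6-dimethylcyclohex-2-enone (from 2-methylcyclohex-2-enone, ethyl formate and MeI), the diol being tied as a cyclic sulfate.
5. Ring order: ring A (bought), ring B (transient), ten-membered ring, lactone; the epoxide is made separately and joined last.

Assumption: atoms are numbered as in germacranolides (C1=C10, C4=C5, C6 lactone O, C7 OH, C8 OAc, C9 ester O, C11=C13, C12 lactone C=O), and (Z)-2-methylbut-2-en-1-ol is taken as commercial.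

## Route

Step 1
Reactants: 1 2-methylcyclohex-2-en-1-one; 2 ethyl formate
Product: 3 (6Z)-6-(hydroxymethylidene)-2-methylcyclohex-2-en-1-one
Conditions: NaH, EtOH (cat.), Et2O, 0 to 23 °C; aq. HCl
Reagents that add atoms: none
Why: Crossed Claisen condensation (formylation) at C6, the only α-carbon whose formylation gives a stabilised enolate; no stereocentre is formed.

Step 2
Reactants: 3 (6Z)-6-(hydroxymethylidene)-2-methylcyclohex-2-en-1-one
Product: 4 rac-1,3-dimethyl-2-oxocyclohex-3-ene-1-carbaldehyde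
Conditions: MeI, K2CO3, acetone, 23 °C
Reagents that add atoms: iodomethane, CI
Why: C-alkylation of the stabilised 2-formyl ketone enolate builds the quaternary carbon (C4) as a racemate, which is resolved kinetically in step 3.

Step 3
Reactants: 4 rac-1,3-dimethyl-2-oxocyclohex-3-ene-1-carbaldehyde (2.2 equiv); 5 hydroxyacetone (1-hydroxypropan-2-one)
Product: 6 (3S,4S)-4-[(1S)-1,3-dimethyl-2-oxocyclohex-3-en-1-yl]-3,4-dihydroxybutan-2-one
Conditions: L-proline (30 mol %), DMSO, 23 °C
Reagents that add atoms: none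
Why: Proline-catalysed enamine aldol of hydroxyacetone (List–Notz) gives the anti (3S,4S)-diol under catalyst control, and because only (S)-4 offers its Felkin–Anh face to the catalyst-preferred approach the reaction is a kinetic resolution that consumes (S)-4, leaves (R)-4 unreacted (removed by chromatography) and gives the (S) quaternary carbon with the new C5–O anti to the ring methyl.

Step 4
Reactants: 6 (3S,4S)-4-[(1S)-1,3-dimethyl-2-oxocyclohex-3-en-1-yl]-3,4-dihydroxybutan-2-one
Product: 8 (4S,5S)-4-acetyl-5-[(1S)-1,3-dimethyl-2-oxocyclohex-3-en-1-yl]-1,3,2-dioxathiolane 2,2-dioxide, via cyclic sulfite 7 (not isolated)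
Conditions: SOCl2, Et3N, CH2Cl2, 0 °C; then RuCl3 (cat.), NaIO4, MeCN/H2O, 0 °C, short contact
Reagents that add atoms: thionyl chloride, O=S(Cl)Cl; sodium periodate, [Na+].[O-]I(=O)(=O)=O
Why: Gao–Sharpless cyclic sulfate formation (cyclic sulfite, then RuO4 oxidation) ties the anti-diol into a cis-disubstituted ring that protects C6–O and makes C5–O a leaving group without touching a stereocentre.

Step 5
Reactants: 8 (4S,5S)-4-acetyl-5-[(1S)-1,3-dimethyl-2-oxocyclohex-3-en-1-yl]-1,3,2-dioxathiolane 2,2-dioxide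
Product: 11 (4S,5E,9Z)-4-hydroxy-6,10-dimethylcyclodeca-5,9-diene-1,3-dione, via tricyclic potassium aldolate 9 (not isolated), via ring-expanded dipotassium sulfate enolate 10 (not isolated)
Conditions: KN(SiMe3)2 (2.2 equiv), THF, −78 to 0 °C; then aq. H2SO4 (2.5 equiv), THF, 23 °C
Reagents that add atoms: none
Why: Proposed new method: the kinetic potassium enolate of the methyl ketone (C8) adds reversibly to the ring ketone (C9) in a six-membered aldol to give alkoxide 9, whose C9–C4 bond is anti-periplanar to the equatorial C5–O bond of the cyclic sulfate, so an irreversible Grob fragmentation drains the aldol equilibrium, expands ring A from six to ten atoms, forms the (E)-C4=C5 alkene stereospecifically from the (4S,5S) relationship, keeps the (Z)-C1=C10 alkene of ring A and leaves C6 (S, untouched) as a sulfate monoester that aqueous acid hydrolyses by S–O cleavage; the closest known reaction types are the Wharton (Grob) fragmentation of 1,3-diol monosulfonates and the one-pot SmI2 Barbier cyclisation/Grob fragmentation.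

Step 6
Reactants: 11 (4S,5E,9Z)-4-hydroxy-6,10-dimethylcyclodeca-5,9-diene-1,3-dione
Product: 12 (4S,5E,9Z)-4-hydroxy-6,10-dimethyl-1,3-dioxocyclodeca-5,9-dien-2-yl acetate (C8 epimers, interconverting)
Conditions: PhI(OAc)2, AcOH, 23 °C
Reagents that add atoms: (diacetoxyiodo)benzene, CC(=O)OI(OC(C)=O)c1ccccc1
Why: α-Acetoxylation of the β-diketone through its enol (hypervalent-iodine ligand coupling) occurs only at the doubly activated C8; the new C8 centre is stereolabile and is fixed in step 8.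

Step 7
Reactants: 12 (4S,5E,9Z)-4-hydroxy-6,10-dimethyl-1,3-dioxocyclodeca-5,9-dien-2-yl acetate; 13 acryloyl chloride
Product: 14 (1S,2E,6Z)-9-(acetyloxy)-3,7-dimethyl-8,10-dioxocyclodeca-2,6-dien-1-yl prop-2-enoate (C8 epimers, interconverting)
Conditions: 2,6-lutidine, CH2Cl2, −40 °C
Reagents that add atoms: none
Why: Acylation of the only hydroxyl by the acid chloride with a weak pyridine base (Einhorn-type esterification) that does not enolise the 2-acetoxy-1,3-diketone; C6 keeps its configuration.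

Step 8
Reactants: 14 (1S,2E,6Z)-9-(acetyloxy)-3,7-dimethyl-8,10-dioxocyclodeca-2,6-dien-1-yl prop-2-enoate
Product: 15 (3aS,4R,6Z,10E,11aS)-3a-hydroxy-6,10-dimethyl-3-methylidene-2,5-dioxo-2,3,3a,4,5,8,9,11a-octahydrocyclodeca[b]furan-4-yl acetate
Conditions: DABCO (30 mol %), MeCN, 23 °C
Reagents that add atoms: none
Why: Intramolecular Morita–Baylis–Hillman reaction: the tether restricts the ammonium enolate to the C7 ketone (five-membered ring), attack on the face that puts C5 and C8 trans on the new lactone is expected to give the trans-fused ring with (S)-C7, and C8, now an ordinary α-acyloxy ketone, is expected to equilibrate under the amine to the epimer with the acetoxy group gauche to the new hydroxyl (hydrogen bond; R by CIP in this ketone).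

Step 9
Reactants: 15 (3aS,4R,6Z,10E,11aS)-3a-hydroxy-6,10-dimethyl-3-methylidene-2,5-dioxo-2,3,3a,4,5,8,9,11a-octahydrocyclodeca[b]furan-4-yl acetate
Product: 16 (3aS,4S,5S,6Z,10E,11aS)-3a,5-dihydroxy-6,10-dimethyl-3-methylidene-2-oxo-2,3,3a,4,5,8,9,11a-octahydrocyclodeca[b]furan-4-yl acetate
Conditions: Me4NBH(OAc)3, MeCN/AcOH, −20 °C
Reagents that add atoms: none
Why: Evans–Saksena hydroxyl-directed reduction: the tertiary C7–OH binds boron and delivers hydride internally to the C9 ketone (1,2-addition), giving the 1,3-anti diol, that is (S) at C9, under acidic conditions that do not epimerise C8 or reduce the acrylate.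

Step 10
Reactants: 17 (Z)-2-methylbut-2-en-1-ol
Product: 18 [(2R,3S)-2,3-dimethyloxiran-2-yl]methanol
Conditions: Ti(OiPr)4 (10 mol %), D-(−)-diethyl tartrate, t-BuOOH, 4 Å sieves, CH2Cl2, −20 °C
Reagents that add atoms: tert-butyl hydroperoxide, CC(C)(C)OO
Why: Katsuki–Sharpless asymmetric epoxidation; the D-(−)-tartrate delivers oxygen to the face that gives the (2R,3S)-epoxy alcohol, and the cis relation of CH2OH and the C3 methyl comes from the (Z)-alkene.

Step 11
Reactants: 18 [(2R,3S)-2,3-dimethyloxiran-2-yl]methanol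
Product: 19 (2S,3S)-2,3-dimethyloxirane-2-carboxylic acid
Conditions: RuCl3 (cat.), NaIO4, CCl4/MeCN/H2O, 23 °C
Reagents that add atoms: water, O
Why: RuO4 oxidation (Sharpless conditions) takes the primary alcohol to the acid without opening the epoxide; the descriptor at C2 changes from R to S only through CIP priorities.

Step 12
Reactants: 16 (3aS,4S,5S,6Z,10E,11aS)-3a,5-dihydroxy-6,10-dimethyl-3-methylidene-2-oxo-2,3,3a,4,5,8,9,11a-octahydrocyclodeca[b]furan-4-yl acetate; 19 (2S,3S)-2,3-dimethyloxirane-2-carboxylic acid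
Product: 21 (3aS,4S,5S,6Z,10E,11aS)-4-(acetyloxy)-3a-hydroxy-6,10-dimethyl-3-methylidene-2-oxo-2,3,3a,4,5,8,9,11a-octahydrocyclodeca[b]furan-5-yl (2S,3S)-2,3-dimethyloxirane-2-carboxylate, via mixed anhydride 20 (not isolated)
Conditions: 2,4,6-trichlorobenzoyl chloride, Et3N, THF, 23 °C; then DMAP, toluene, 23 °C
Reagents that add atoms: none
Why: Yamaguchi esterification acylates only the secondary allylic C9–OH (the tertiary C7–OH is inert), with retention at C9 and at both epoxide carbons.

## Compound list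

1 | 2-methylcyclohex-2-en-1-one | CC1=CCCCC1=O | starting material
2 | ethyl formate | CCOC=O | starting material
3 | (6Z)-6-(hydroxymethylidene)-2-methylcyclohex-2-en-1-one | CC1=CCC/C(=C/O)C1=O | intermediate
4 | rac-1,3-dimethyl-2-oxocyclohex-3-ene-1-carbaldehyde | CC1=CCCC(C)(C=O)C1=O | intermediate
5 | hydroxyacetone (1-hydroxypropan-2-one) | CC(=O)CO | starting material
6 | (3S,4S)-4-[(1S)-1,3-dimethyl-2-oxocyclohex-3-en-1-yl]-3,4-dihydroxybutan-2-one | CC(=O)[C@@H](O)[C@@H](O)[C@]1(C)CCC=C(C)C1=O | intermediate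
7 | (4S,5S)-4-acetyl-5-[(1S)-1,3-dimethyl-2-oxocyclohex-3-en-1-yl]-1,3,2-dioxathiolane 2-oxide (cyclic sulfite, both sulfur epimers) | CC(=O)[C@H]1OS(=O)O[C@H]1[C@]2(C)CCC=C(C)C2=O | intermediate
8 | (4S,5S)-4-acetyl-5-[(1S)-1,3-dimethyl-2-oxocyclohex-3-en-1-yl]-1,3,2-dioxathiolane 2,2-dioxide (cyclic sulfate) | CC(=O)[C@H]1OS(=O)(=O)O[C@H]1[C@]2(C)CCC=C(C)C2=O | intermediate
9 | potassium alkoxide of the tricyclic aldol (3S,4S,4aS)-8a-hydroxy-4a,8-dimethyl-3,4-(sulfonyldioxy)-3,4,4a,5,6,8a-hexahydronaphthalen-2(1H)-one (either 8a epimer) | [K+].O=C1CC2([O-])C(C)=CCC[C@@]2(C)[C@@H]2OS(=O)(=O)O[C@H]12 | intermediate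
10 | dipotassium salt (enolate and sulfate monoester) of (4S,5E,9Z)-6,10-dimethyl-4-(sulfooxy)cyclodeca-5,9-diene-1,3-dione | [K+].[K+].[O-]S(=O)(=O)O[C@H]1/C=C(\C)CC/C=C(/C)C(=O)C=C1[O-] | intermediate
11 | (4S,5E,9Z)-4-hydroxy-6,10-dimethylcyclodeca-5,9-diene-1,3-dione | O[C@H]1/C=C(\C)CC/C=C(/C)C(=O)CC1=O | intermediate
12 | (4S,5E,9Z)-4-hydroxy-6,10-dimethyl-1,3-dioxocyclodeca-5,9-dien-2-yl acetate (C8 epimers, interconverting) | O[C@H]1/C=C(\C)CC/C=C(/C)C(=O)C(OC(C)=O)C1=O | intermediate
13 | acryloyl chloride | C=CC(Cl)=O | starting material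
14 | (1S,2E,6Z)-9-(acetyloxy)-3,7-dimethyl-8,10-dioxocyclodeca-2,6-dien-1-yl prop-2-enoate (C8 epimers, interconverting) | C=CC(=O)O[C@H]1/C=C(\C)CC/C=C(/C)C(=O)C(OC(C)=O)C1=O | intermediate
15 | (3aS,4R,6Z,10E,11aS)-3a-hydroxy-6,10-dimethyl-3-methylidene-2,5-dioxo-2,3,3a,4,5,8,9,11a-octahydrocyclodeca[b]furan-4-yl acetate | C=C1C(=O)O[C@H]2/C=C(\C)CC/C=C(/C)C(=O)[C@H](OC(C)=O)[C@]12O | intermediate
16 | (3aS,4S,5S,6Z,10E,11aS)-3a,5-dihydroxy-6,10-dimethyl-3-methylidene-2-oxo-2,3,3a,4,5,8,9,11a-octahydrocyclodeca[b]furan-4-yl acetate | C=C1C(=O)O[C@H]2/C=C(\C)CC/C=C(/C)[C@H](O)[C@H](OC(C)=O)[C@]12O | intermediate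
17 | (Z)-2-methylbut-2-en-1-ol | C/C=C(/C)CO | starting material
18 | [(2R,3S)-2,3-dimethyloxiran-2-yl]methanol | OC[C@@]1(C)O[C@H]1C | intermediate
19 | (2S,3S)-2,3-dimethyloxirane-2-carboxylic acid | OC(=O)[C@@]1(C)O[C@H]1C | intermediate
20 | (2S,3S)-2,3-dimethyloxirane-2-carboxylic 2,4,6-trichlorobenzoic anhydride | O=C(OC(=O)[C@@]1(C)O[C@H]1C)c1c(Cl)cc(Cl)cc1Cl | intermediate
21 | (3aS,4S,5S,6Z,10E,11aS)-4-(acetyloxy)-3a-hydroxy-6,10-dimethyl-3-methylidene-2-oxo-2,3,3a,4,5,8,9,11a-octahydrocyclodeca[b]furan-5-yl (2S,3S)-2,3-dimethyloxirane-2-carboxylate | C=C1C(=O)O[C@H]2/C=C(\C)CC/C=C(/C)[C@H](OC(=O)[C@@]3(C)O[C@H]3C)[C@H](OC(C)=O)[C@]12O | target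

## Step count and risks

Total steps: 12. Longest linear sequence: 10 steps (steps 1 to 9, then 12).

**Step 5 (the proposed new step).** The risks are E1cB loss of the sulfate from a C6 enolate and slow aldol addition to the hindered ring ketone. The fallback uses known, stepwise chemistry; it sets out from 8 and comes back at 11. Treat 8 with Me3SiOTf and Et3N to get the kinetic silyl enol ether (4S,5S)-4-[(1S)-1,3-dimethyl-2-oxocyclohex-3-en-1-yl]-5-{1-[(trimethylsilyl)oxy]ethenyl}-1,3,2-dioxathiolane 2,2-dioxide F3. Close ring B by an intramolecular Mukaiyama aldol (BF3·OEt2, CH2Cl2, −78 °C) and isolate the bicyclic aldol (3S,4S,4aS)-8a-hydroxy-4a,8-dimethyl-3,4-(sulfonyldioxy)-3,4,4a,5,6,8a-hexahydronaphthalen-2(1H)-one F4. Then run a classical Wharton fragmentation with KOtBu in t-BuOH/THF and hydrolyse the sulfate monoester with dilute H2SO4 to reach 11.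

**Step 3.** The risks are weak matched/mismatched discrimination of the racemic aldehyde and amine-induced deformylation of the β-keto aldehyde. The fallback sets out from 4 and comes back at 6. Condense rac-4 with (1R,2R)-N,N′-dimethyl-1,2-diphenylethane-1,2-diamine (sieves, Et2O) and separate the diastereomeric aminals by chromatography. Take the one derived from the (S)-aldehyde, (4R,5R)-2-[(1S)-1,3-dimethyl-2-oxocyclohex-3-en-1-yl]-1,3-dimethyl-4,5-diphenylimidazolidine F1, and hydrolyse it (aq. HCl, Et2O, 0 °C) to (1S)-1,3-dimethyl-2-oxocyclohex-3-ene-1-carbaldehyde F2. Run the same L-proline aldol with 5 on this single enantiomer (1 equiv, no resolution needed) to reach 6.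

**Step 8.** The acidic 2-acetoxy-1,3-diketone may tie up the amine catalyst, and the lactone fusion and the C8 epimer ratio rest on conformational arguments. The fallback removes the 1,3-diketone before the cyclisation; it sets out from 14 and comes back at 21. Reduce the enone carbonyl of 14 first under Luche conditions (NaBH4, CeCl3, MeOH, −78 °C; the doubly α-oxygenated C7 ketone is masked as its hemiketal) to (1S,2E,6Z,8S,9S)-9-(acetyloxy)-8-hydroxy-3,7-dimethyl-10-oxocyclodeca-2,6-dien-1-yl prop-2-enoate F5, separating C8/C9 isomers if needed. Esterify with 19 (Yamaguchi conditions) to (1S,2E,6Z,8S,9S)-9-(acetyloxy)-3,7-dimethyl-10-oxo-1-(prop-2-enoyloxy)cyclodeca-2,6-dien-8-yl (2S,3S)-2,3-dimethyloxirane-2-carboxylate F6. Then run the DABCO Morita–Baylis–Hillman lactonisation on F6, which gives 21 directly.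

Further compounds

F1 | step 3 | (4R,5R)-2-[(1S)-1,3-dimethyl-2-oxocyclohex-3-en-1-yl]-1,3-dimethyl-4,5-diphenylimidazolidine | CN1C([C@]2(C)CCC=C(C)C2=O)N(C)[C@H](c2ccccc2)[C@H]1c1ccccc1
F2 | step 3 | (1S)-1,3-dimethyl-2-oxocyclohex-3-ene-1-carbaldehyde | O=C[C@]1(C)CCC=C(C)C1=O
F3 | step 5 | (4S,5S)-4-[(1S)-1,3-dimethyl-2-oxocyclohex-3-en-1-yl]-5-{1-[(trimethylsilyl)oxy]ethenyl}-1,3,2-dioxathiolane 2,2-dioxide | C=C(O[Si](C)(C)C)[C@H]1OS(=O)(=O)O[C@H]1[C@]2(C)CCC=C(C)C2=O
F4 | step 5 | (3S,4S,4aS)-8a-hydroxy-4a,8-dimethyl-3,4-(sulfonyldioxy)-3,4,4a,5,6,8a-hexahydronaphthalen-2(1H)-one | O=C1CC2(O)C(C)=CCC[C@@]2(C)[C@@H]2OS(=O)(=O)O[C@H]12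
F5 | step 8 | (1S,2E,6Z,8S,9S)-9-(acetyloxy)-8-hydroxy-3,7-dimethyl-10-oxocyclodeca-2,6-dien-1-yl prop-2-enoate | C=CC(=O)O[C@H]1/C=C(\C)CC/C=C(/C)[C@H](O)[C@H](OC(C)=O)C1=O
F6 | step 8 | (1S,2E,6Z,8S,9S)-9-(acetyloxy)-3,7-dimethyl-10-oxo-1-(prop-2-enoyloxy)cyclodeca-2,6-dien-8-yl (2S,3S)-2,3-dimethyloxirane-2-carboxylate | C=CC(=O)O[C@H]1/C=C(\C)CC/C=C(/C)[C@H](OC(=O)[C@@]2(C)O[C@H]2C)[C@H](OC(C)=O)C1=O
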